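C5–propenyl is cut first (Suzuki–Miyaura), then C2–C3 of the dihydrofuran ring C (carbene C–H insertion), then O1–C2 (Mitsunobu). This leaves 2'-hydroxy-3'-methoxyacetophenone (ring A with C3 and its methyl), syringaldehyde (ring B with C2) and a propenylboronate.
Enabling feature: once O1–C2 exists, C2–H is alpha to O1 and benzylic to the electron-rich ring B, and O1–C7a–C3a hold it 1,5 to C3. A carbene at C3 can therefore take this unfunctionalised C–H bond and close ring C.
Helpers: C3 enters at the ketone oxidation level (acetyl, hydrazone, diazo; N2 leaves in the event). Br at C5 stands in for the carbene- and acid-sensitive propenyl group, and a MOM ether masks the ring B hydroxyl.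
Forward order: rings A and B are bought and joined at O1–C2, ring C is closed at C2–C3, C2 is equilibrated, and the propenyl chain goes on last.
Stereochemistry: C3 (S) comes from the chiral dirhodium catalyst. C2 forms cis (R) and is then turned trans (S) under control of C3 by acid-induced reversible O1–C2 opening once the ring B hydroxyl is free. The E alkene comes from the boronate.

Key step: step 6

Assumption: one enantiomer of Rh2(PTAD)4 (PTAD = N-phthaloyl-(1-adamantyl)glycinate) is taken to open the carbene face that leads to 3S. The sense of induction is not assigned in advance, and the two enantiomers are equally available.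

Step 1
Reactants: 1 1-(2-hydroxy-3-methoxyphenyl)ethan-1-one
Product: 2 1-(5-bromo-2-hydroxy-3-methoxyphenyl)ethan-1-one
Conditions: NBS (1.05 equiv), MeCN, 0 °C to rt
Reagents that add atoms: N-bromosuccinimide, O=C1CCC(=O)N1Br
Why: Electrophilic aromatic bromination, in which the free hydroxyl directs to its only open ortho/para position (C5, para), a site that is also meta to the acetyl group.

Step 2
Reactants: 3 syringaldehyde (4-hydroxy-3,5-dimethoxybenzaldehyde)
Product: 4 3,5-dimethoxy-4-(methoxymethoxy)benzaldehyde
Conditions: MOMCl, i-Pr2NEt, CH2Cl2, 0 °C to rt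
Reagents that add atoms: chloromethyl methyl ether, COCCl
Why: O-alkylation of the phenol (MOM protection), chosen because the acetal should survive hydrazine, MnO2 and the carbene and leaves under the acid that step 7 needs anyway.

Step 3
Reactants: 4 3,5-dimethoxy-4-(methoxymethoxy)benzaldehyde
Product: 5 [3,5-dimethoxy-4-(methoxymethoxy)phenyl]methanol
Conditions: NaBH4, MeOH, 0 °C
Reagents that add atoms: none
Why: Borohydride reduction of an aromatic aldehyde to the primary benzylic alcohol, to which the acetal and the aryl ethers are inert.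

Step 4
Reactants: 2 1-(5-bromo-2-hydroxy-3-methoxyphenyl)ethan-1-one; 5 [3,5-dimethoxy-4-(methoxymethoxy)phenyl]methanol
Product: 6 1-(5-bromo-2-{[3,5-dimethoxy-4-(methoxymethoxy)phenyl]methoxy}-3-methoxyphenyl)ethan-1-one
Conditions: PPh3, DIAD, THF, 0 °C to rt
Reagents that add atoms: none
Why: Mitsunobu etherification, in which the acidic phenol is alkylated at oxygen by the primary benzylic alcohol activated as its oxyphosphonium salt, so the labile electron-rich benzylic halide need not be isolated and O1–C2 is formed.

Step 5
Reactants: 6 the aryl benzyl ether ketone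
Product: 7 hydrazone of 6, [1-(5-bromo-2-{[3,5-dimethoxy-4-(methoxymethoxy)phenyl]methoxy}-3-methoxyphenyl)ethylidene]hydrazine (E/Z mixture)
Conditions: N2H4·H2O (10 equiv), AcOH (cat.), EtOH, 80 °C
Reagents that add atoms: hydrazine (used as the hydrate), NN
Why: Hydrazone formation by condensation, where the large excess of hydrazine suppresses azine formation, the aryl bromide, acetal and benzylic ether are inert, and both C=N isomers lead to the same diazoalkane.

Step 6
Reactants: 7 hydrazone of 6
Product: 9 cis-(2R,3S)-5-bromo-2-[3,5-dimethoxy-4-(methoxymethoxy)phenyl]-7-methoxy-3-methyl-2,3-dihydrobenzofuran, via diazoalkane 8 (not isolated)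
Conditions: MnO2 (8 equiv), CH2Cl2, 0 °C, dark; filter (Celite); add slowly to Rh2(PTAD)4 (1 mol %, whichever enantiomer gives 3S), CH2Cl2, 0 °C
Reagents that add atoms: none
Why: MnO2 dehydrogenates the N-unsubstituted hydrazone to the aryl methyl diazoalkane 8, which loses N2 on Rh2(PTAD)4 to give a rhodium-bound donor/donor carbene at C3; this takes the hydridic C2–H as hydride, and the resulting oxocarbenium/rhodium-alkyl pair collapses at once to the C2–C3 bond. The closest known reaction type is the enantioselective intramolecular C–H insertion of donor/donor rhodium carbenes made from o-(benzyloxy)aryl ketone hydrazones, which gives cis-2,3-disubstituted 2,3-dihydrobenzofurans. Ring C closes as a 1,5-insertion through a five-membered cyclic transition state, the only ring size within reach because O1, C7a and C3a hold C2–H over the carbene carbon. C3 is set by the chiral carboxylate pocket, which leaves one carbene face open, and C2 is set by which of the two enantiotopic benzylic hydrogens is delivered, the compact transition state placing ring B and the methyl group on the same face (cis). The step needs chemoselectivity for insertion over the 1,2-hydride shift from the methyl group (styrene formation) and over azine formation; the double activation of C2–H by O1 and ring B, its proximity, the bulky adamantyl ligands, low temperature and slow addition should secure it. Bromine in place of the propenyl group removes the only alkene that could be cyclopropanated.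

Step 7
Reactants: 9 cis-(2R,3S) MOM-protected bromide
Product: 12 trans-bromophenol 4-[(2S,3S)-5-bromo-7-methoxy-3-methyl-2,3-dihydrobenzofuran-2-yl]-2,6-dimethoxyphenol, via cis-bromophenol 10 (not isolated), via ring-opened benzylic cation 11 (not isolated)
Conditions: TFA (10 vol %), H2O (5 equiv), CH2Cl2, 0 °C to rt
Reagents that add atoms: none
Why: Acid hydrolysis of the MOM acetal frees the para-hydroxyl of ring B, after which protonation of O1 allows reversible O1–C2 heterolysis to the p-hydroxybenzylic cation 11 (a protonated p-quinone methide) and 5-exo-trig re-closure, the known acid-induced cis-to-trans epimerisation of 2-aryl-2,3-dihydrobenzofurans, so that C2 settles anti to the C3 methyl group (2S) under thermodynamic control by the untouched C3 centre.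

Step 8
Reactants: 12 trans-bromophenol; 13 (E)-prop-1-enylboronic acid pinacol ester
Product: 14 Odoratisol A, 4-{(2S,3S)-7-methoxy-3-methyl-5-[(E)-prop-1-enyl]-2,3-dihydrobenzofuran-2-yl}-2,6-dimethoxyphenol
Conditions: Pd(OAc)2 (3 mol %), SPhos (6 mol %), K3PO4 (3 equiv), THF–H2O (10:1), 50 °C
Reagents that add atoms: none
Why: Suzuki–Miyaura coupling, in which zerovalent palladium inserts into the C5–Br bond and the alkenyl group is transferred with retention of the E geometry, the free phenol is tolerated, and the moderate temperature leaves C2 and C3 undisturbed.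

Compound list
1 | 1-(2-hydroxy-3-methoxyphenyl)ethan-1-one | CC(=O)c1cccc(OC)c1O | starting material
2 | 1-(5-bromo-2-hydroxy-3-methoxyphenyl)ethan-1-one | CC(=O)c1cc(Br)cc(OC)c1O | intermediate
3 | syringaldehyde | COc1cc(C=O)cc(OC)c1O | starting material
4 | 3,5-dimethoxy-4-(methoxymethoxy)benzaldehyde | COCOc1c(OC)cc(C=O)cc1OC | intermediate
5 | [3,5-dimethoxy-4-(methoxymethoxy)phenyl]methanol | COCOc1c(OC)cc(CO)cc1OC | intermediate
6 | 1-(5-bromo-2-{[3,5-dimethoxy-4-(methoxymethoxy)phenyl]methoxy}-3-methoxyphenyl)ethan-1-one | CC(=O)c1cc(Br)cc(OC)c1OCc1cc(OC)c(OCOC)c(OC)c1 | intermediate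
7 | hydrazone of 6 (E/Z mixture) | CC(=NN)c1cc(Br)cc(OC)c1OCc1cc(OC)c(OCOC)c(OC)c1 | intermediate
8 | 5-bromo-1-(1-diazoethyl)-2-{[3,5-dimethoxy-4-(methoxymethoxy)phenyl]methoxy}-3-methoxybenzene | CC(=[N+]=[N-])c1cc(Br)cc(OC)c1OCc1cc(OC)c(OCOC)c(OC)c1 | intermediate
9 | cis-(2R,3S)-5-bromo-2-[3,5-dimethoxy-4-(methoxymethoxy)phenyl]-7-methoxy-3-methyl-2,3-dihydrobenzofuran | Brc1cc(OC)c2c(c1)[C@H](C)[C@H](c1cc(OC)c(OCOC)c(OC)c1)O2 | intermediate
10 | cis-bromophenol, 4-[(2R,3S)-5-bromo-7-methoxy-3-methyl-2,3-dihydrobenzofuran-2-yl]-2,6-dimethoxyphenol | Brc1cc(OC)c2c(c1)[C@H](C)[C@H](c1cc(OC)c(O)c(OC)c1)O2 | intermediate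
11 | ring-opened p-hydroxybenzylic cation (protonated p-quinone methide), C3 configuration unchanged | C[C@@H](c1cc(Br)cc(OC)c1O)[CH+]c1cc(OC)c(O)c(OC)c1 | intermediate
12 | trans-bromophenol, 4-[(2S,3S)-5-bromo-7-methoxy-3-methyl-2,3-dihydrobenzofuran-2-yl]-2,6-dimethoxyphenol | Brc1cc(OC)c2c(c1)[C@H](C)[C@@H](c1cc(OC)c(O)c(OC)c1)O2 | intermediate
13 | (E)-prop-1-enylboronic acid pinacol ester | C/C=C/B1OC(C)(C)C(C)(C)O1 | starting material
14 | Odoratisol A | C/C=C/c1cc(OC)c2c(c1)[C@H](C)[C@@H](c1cc(OC)c(O)c(OC)c1)O2 | target

Total step count: 8. Longest linear sequence: 7 steps (steps 2 to 8, from syringaldehyde 3 to 14).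

Steps most likely to fail

Step 6. The 1,2-hydride migration from the methyl group within the carbene may outrun insertion, or the catalyst pocket may discriminate the carbene faces poorly.
- The fallback sets out from 6 and returns at 12. It replaces the donor/donor carbene with a donor/acceptor carbene that has no migrating hydrogen, and the methyl group is made from an ester afterwards.
- Ketone 6 is oxidised with SeO2 in pyridine at 100 °C to the alpha-keto acid F1. This is esterified (MeI, K2CO3, DMF) to the methyl alpha-keto ester F2.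
- Condensation with TsNHNH2 gives the tosylhydrazone F3, and DBU in CH2Cl2 eliminates sulfinate to give the aryldiazoacetate F4.
- Rh2(PTTL)4 (PTTL = N-phthaloyl-tert-leucinate; the catalyst enantiomer is chosen to give 2S) in toluene at −60 °C should give the cis ester F5. This is the same 1,5-insertion into C2–H, but C2 is now the centre that is kept.
- NaOMe in MeOH epimerises C3 through the ester enolate to the trans ester F6.
- i-Bu2AlH gives the primary alcohol F7, MsCl/Et3N gives the mesylate F8, and LiBHEt3 at 0 °C gives the trans 3-methyl MOM ether F9.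
- The acid treatment of step 7 then removes the acetal to give 12.

Step 7. Proton loss from C3 of the ring-opened cation followed by re-protonation may erode the enantiomeric purity. The equilibration may also stop short, or the released formaldehyde may alkylate the electron-rich rings.
- The fallback sets out from 9 and returns at 12. It replaces the equilibrium with an irreversible opening followed by a kinetically controlled oxidative closure.
- Et3SiH/TFA in CH2Cl2 at −20 °C traps the C2 cation as soon as it forms (ionic hydrogenation). It also cleaves the acetal and reduces its carbon, so no formaldehyde arises.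
- This gives the (R)-1,2-diarylpropane bisphenol F10, in which only the C3 centre remains.
- Ag2O in CH2Cl2 oxidises the 4-alkyl-2,6-dimethoxyphenol of ring B to the p-quinone methide F11.
- F11 is captured at once by the ring A hydroxyl in a 5-exo-trig oxa-Michael addition. Allylic strain around C3 steers this closure to the trans isomer 12, as in the biomimetic closure of this neolignan class.

Step 5. The hydrazone may condense with a second ketone to the azine, the condensation at the ortho-substituted ketone may be slow, or the N-unsubstituted hydrazone may decompose on storage.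
- The fallback sets out from 6 and returns at 9. It changes the diazo precursor and the way it is unmasked.
- Ketone 6 is condensed with 2-(trifluoromethyl)benzenesulfonyl hydrazide (MeOH, rt) to the N-sulfonylhydrazone F12, which cannot form an azine.
- NaH in CH2Cl2 at 0 °C in the presence of Rh2(PTAD)4 (enantiomer chosen for the configuration of 9) expels sulfinate (Bamford–Stevens reaction). This releases diazoalkane 8 slowly in the flask, and 8 goes on to 9 without any oxidant.

Further compounds
F1 | step 6 | 2-(5-bromo-2-{[3,5-dimethoxy-4-(methoxymethoxy)phenyl]methoxy}-3-methoxyphenyl)-2-oxoacetic acid | OC(=O)C(=O)c1cc(Br)cc(OC)c1OCc1cc(OC)c(OCOC)c(OC)c1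
F2 | step 6 | methyl ester of F1 | COC(=O)C(=O)c1cc(Br)cc(OC)c1OCc1cc(OC)c(OCOC)c(OC)c1
F3 | step 6 | tosylhydrazone of F2 | COC(=O)C(=NNS(=O)(=O)c1ccc(C)cc1)c1cc(Br)cc(OC)c1OCc1cc(OC)c(OCOC)c(OC)c1
F4 | step 6 | methyl 2-aryl-2-diazoacetate | COC(=O)C(=[N+]=[N-])c1cc(Br)cc(OC)c1OCc1cc(OC)c(OCOC)c(OC)c1
F5 | step 6 | methyl cis-(2S,3R)-5-bromo-2-[3,5-dimethoxy-4-(methoxymethoxy)phenyl]-7-methoxy-2,3-dihydrobenzofuran-3-carboxylate | Brc1cc(OC)c2c(c1)[C@@H](C(=O)OC)[C@@H](c1cc(OC)c(OCOC)c(OC)c1)O2
F6 | step 6 | methyl trans-(2S,3S)-5-bromo-2-[3,5-dimethoxy-4-(methoxymethoxy)phenyl]-7-methoxy-2,3-dihydrobenzofuran-3-carboxylate | Brc1cc(OC)c2c(c1)[C@H](C(=O)OC)[C@@H](c1cc(OC)c(OCOC)c(OC)c1)O2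
F7 | step 6 | trans-(2S,3R)-3-hydroxymethyl compound | Brc1cc(OC)c2c(c1)[C@H](CO)[C@@H](c1cc(OC)c(OCOC)c(OC)c1)O2
F8 | step 6 | mesylate of F7 | Brc1cc(OC)c2c(c1)[C@H](COS(C)(=O)=O)[C@@H](c1cc(OC)c(OCOC)c(OC)c1)O2
F9 | step 6 | trans-(2S,3S)-5-bromo-2-[3,5-dimethoxy-4-(methoxymethoxy)phenyl]-7-methoxy-3-methyl-2,3-dihydrobenzofuran | Brc1cc(OC)c2c(c1)[C@H](C)[C@@H](c1cc(OC)c(OCOC)c(OC)c1)O2
F10 | step 7 | 4-bromo-2-[(2R)-1-(4-hydroxy-3,5-dimethoxyphenyl)propan-2-yl]-6-methoxyphenol | C[C@@H](c1cc(Br)cc(OC)c1O)Cc1cc(OC)c(O)c(OC)c1
F11 | step 7 | p-quinone methide of F10, 4-[(2R)-2-(5-bromo-2-hydroxy-3-methoxyphenyl)propylidene]-2,6-dimethoxycyclohexa-2,5-dien-1-one | C[C@@H](c1cc(Br)cc(OC)c1O)C=C1C=C(OC)C(=O)C(OC)=C1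
F12 | step 5 | N-[2-(trifluoromethyl)benzenesulfonyl]hydrazone of 6 | CC(=NNS(=O)(=O)c1ccccc1C(F)(F)F)c1cc(Br)cc(OC)c1OCc1cc(OC)c(OCOC)c(OC)c1
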